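**Plan**
- Retrosynthesis: with the acyl chain numbered from the ester carbonyl (C1) to the methyl end (C26), the cuts are the ester C–O bond and the C8–C9 bond. The four methylenes C5–C8 are traced back to the four ring carbons of a 2,5-disubstituted thiophene.
- Forward: 4-(thiophen-2-yl)butanoic acid 1 (C1–C8) is esterified with 2-phenylethanol 2 to ester 3. Octadecanoyl chloride 4 (C9–C26) is then joined to the free alpha carbon of the thiophene by Friedel–Crafts acylation.
- The C9 ketone is reduced to CH2, and Raney Ni then excises sulfur and opens the heterocycle into the saturated C5–C8 segment. Carbon count: 4 + 4 + 18 = 26.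
- No ring of the target is built. The phenyl ring arrives with 2, and the thiophene is a purchased, temporary ring.
- The target has no stereocentre, so nothing has to be set or preserved.

Key step: step 2

Remark: compounds 1, 2 and 4 are assumed to be purchasable. "C5" of the thiophene means the ring position; it becomes C8 of the final chain.

Step 1
Reactants: 1 4-(thiophen-2-yl)butanoic acid; 2 2-phenylethanol
Product: 3 2-phenylethyl 4-(thiophen-2-yl)butanoate
Conditions: DCC (1.1 equiv), DMAP (0.1 equiv), CH2Cl2, 0 °C to rt
Reagents that add atoms: none
Why: Steglich esterification; DCC activates the carboxyl group and DMAP relays the acyl group to the unhindered primary alcohol under neutral conditions that leave the thiophene untouched.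

Step 2
Reactants: 3 2-phenylethyl 4-(thiophen-2-yl)butanoate; 4 octadecanoyl chloride (stearoyl chloride)
Product: 5 2-phenylethyl 4-(5-octadecanoylthiophen-2-yl)butanoate
Conditions: SnCl4 (1.3 equiv) added to 3 and 4 in CH2Cl2, −10 to 0 °C; then cold 1 M HCl
Reagents that add atoms: none
Why: Friedel–Crafts acylation of a 2-alkylthiophene: SnCl4 ionises 4 to the octadecanoyl cation, which adds to ring carbon C5 to give a sulfur-stabilised sigma complex, and loss of the C5 proton restores the aromatic ring with the C8–C9 bond of the future chain in place. The closest known reaction type is the SnCl4-mediated acylation of thiophene and its 2-alkyl homologues with aliphatic acid chlorides. No ring is closed and no stereocentre is created, so neither a closure mode nor a stereocontrol element is involved. The step needs site selectivity for thiophene C5 over C3, C4 and the phenyl ring: attack at the free alpha position gives the best-stabilised sigma complex, the alkyl group at C2 also directs to C5, and a monoalkylbenzene is far less nucleophilic than a 2-alkylthiophene and should not be acylated under SnCl4. The ester binds the Lewis acid only reversibly, which the slight excess of SnCl4 allows for, and the ketone formed deactivates the ring against a second acylation.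

Step 3
Reactants: 5 2-phenylethyl 4-(5-octadecanoylthiophen-2-yl)butanoate
Product: 7 2-phenylethyl 4-(5-octadecylthiophen-2-yl)butanoate, via thienyl carbinol 6 (not isolated)
Conditions: Et3SiH (2.5 equiv), TFA/CH2Cl2, 0 °C to rt
Reagents that add atoms: none
Why: Ionic hydrogenation of an aryl ketone; the protonated thienyl ketone takes hydride from Et3SiH to give carbinol 6, which ionises in TFA to a thiophene-stabilised carbocation that takes a second hydride, while the ester and the phenyl ring are inert to this reagent pair.

Step 4
Reactants: 7 2-phenylethyl 4-(5-octadecylthiophen-2-yl)butanoate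
Product: 8 2-phenylethyl hexacosanoate (phenylethyl n-hexacosanoate)
Conditions: Raney Ni (W-2, washed neutral, large excess), H2 (1 atm), THF, reflux
Reagents that add atoms: none
Why: Raney Ni hydrodesulfurisation of a 2,5-dialkylthiophene; both C–S bonds are cleaved on the nickel surface and the freed C4 unit is saturated to become C5–C8 of the chain, while the ester and the isolated benzene ring should not be reduced at this temperature and pressure, and the non-alcoholic solvent avoids ester exchange.

**Compound list**
1 | 4-(thiophen-2-yl)butanoic acid | OC(=O)CCCc1cccs1 | starting material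
2 | 2-phenylethanol | OCCc1ccccc1 | starting material
3 | 2-phenylethyl 4-(thiophen-2-yl)butanoate | O=C(CCCc1cccs1)OCCc1ccccc1 | intermediate
4 | octadecanoyl chloride (stearoyl chloride) | CCCCCCCCCCCCCCCCCC(=O)Cl | starting material
5 | 2-phenylethyl 4-(5-octadecanoylthiophen-2-yl)butanoate | CCCCCCCCCCCCCCCCCC(=O)c1ccc(CCCC(=O)OCCc2ccccc2)s1 | intermediate
6 | 2-phenylethyl 4-[5-(1-hydroxyoctadecyl)thiophen-2-yl]butanoate (racemic carbinol) | CCCCCCCCCCCCCCCCCC(O)c1ccc(CCCC(=O)OCCc2ccccc2)s1 | intermediate (not isolated)
7 | 2-phenylethyl 4-(5-octadecylthiophen-2-yl)butanoate | CCCCCCCCCCCCCCCCCCc1ccc(CCCC(=O)OCCc2ccccc2)s1 | intermediate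
8 | 2-phenylethyl hexacosanoate | CCCCCCCCCCCCCCCCCCCCCCCCCC(=O)OCCc1ccccc1 | target

**Step count**
Total steps: 4. Longest linear sequence: 4 steps (1 → 3 → 5 → 7 → 8).

**Steps most likely to fail**

1. Step 3. The thiophene ring may be reduced further to the thiolane by continued ionic hydrogenation, or the electron-rich dialkylthiophene may oligomerise in the acid before the carbonyl is fully deoxygenated. A thiolane formed this way would still be desulfurised in step 4. Fallback: setting out from 5, the ketone would be condensed with ethane-1,2-dithiol under BF3·OEt2 in CH2Cl2 to give the dithiolane 2-phenylethyl 4-[5-(2-heptadecyl-1,3-dithiolan-2-yl)thiophen-2-yl]butanoate F1. Raney Ni with H2 in THF would then remove all three sulfur atoms in one operation (Mozingo reduction together with the thiophene desulfurisation), and the route is rejoined at 8.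

2. Step 4. Hydrogenolysis may stop short and leave sulfur-containing or olefinic material; the phenethyl ester may be exchanged or cleaved on insufficiently washed nickel; the phenyl ring may be partly hydrogenated; and the waxy product may be lost by adsorption on the large nickel excess. Fallback: setting out from 7, saponification (NaOH, aqueous ethanol, then HCl) would give 4-(5-octadecylthiophen-2-yl)butanoic acid F2. Desulfurisation of F2 with Raney Ni in hot aqueous-ethanolic NaOH, followed by acidification, would give hexacosanoic acid F3, with no phenyl ring or exchangeable ester present while the nickel acts. Acid-catalysed esterification of F3 with 2 (TsOH, toluene, Dean–Stark) would come back to the route at 8.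

3. Step 2. The thiophene may oligomerise under the Lewis acid, the acylation may stall because the ester ties up SnCl4, or attack may be diverted to other ring positions. Fallback: setting out from 3, NBS in DMF at 0 °C would brominate the free alpha position to give 2-phenylethyl 4-(5-bromothiophen-2-yl)butanoate F4. Sonogashira coupling of F4 with octadec-1-yne (Pd(PPh3)2Cl2, CuI, Et3N, 60 °C) would form the same C8–C9 bond and give 2-phenylethyl 4-[5-(octadec-1-yn-1-yl)thiophen-2-yl]butanoate F5. The Raney Ni and H2 treatment of step 4 would then saturate the alkyne and excise sulfur together, coming back to the route at 8.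

**Further compounds**
F1 | step 3 | 2-phenylethyl 4-[5-(2-heptadecyl-1,3-dithiolan-2-yl)thiophen-2-yl]butanoate | CCCCCCCCCCCCCCCCCC1(SCCS1)c1ccc(CCCC(=O)OCCc2ccccc2)s1
F2 | step 4 | 4-(5-octadecylthiophen-2-yl)butanoic acid | CCCCCCCCCCCCCCCCCCc1ccc(CCCC(=O)O)s1
F3 | step 4 | hexacosanoic acid | CCCCCCCCCCCCCCCCCCCCCCCCCC(=O)O
F4 | step 2 | 2-phenylethyl 4-(5-bromothiophen-2-yl)butanoate | O=C(CCCc1ccc(Br)s1)OCCc1ccccc1
F5 | step 2 | 2-phenylethyl 4-[5-(octadec-1-yn-1-yl)thiophen-2-yl]butanoate | CCCCCCCCCCCCCCCCC#Cc1ccc(CCCC(=O)OCCc2ccccc2)s1
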